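It is easy to count the first nucleophile as charged and forget that the protic impurity may take some of it.

| setting | summer | noon | flask |
|---|---|---|---|
| starting material | 0.16 M | 0.16 M | 0.16 M |
| first nucleophile | 1.3 equiv | 3 equiv | 2.00 equiv |
| second nucleophile | 4 equiv | 4 equiv | 4.00 equiv |
| protic impurity | 0.080 M | 0.080 M | 0.0800 M |
| remark | run made earlier | run made earlier |  |
| time |  |  | 10 h |

| run | time / h | other capture product / % | target / % | starting material / % |
|---|---|---|---|---|
| summer | 0.667 | 65.7 | 33.8 | 0.1 |
| summer | 1.00 | 66.4 | 34.1 | 0.3 |
| summer | 2.00 | 66.3 | 34.4 | 0 |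
| summer | 3.00 | 66.1 | 34.5 | 0 |
| summer | 5.00 | 65.5 | 34.3 | 0 |
| summer | 8.00 | 65.7 | 33.9 | 0 |
| noon | 1.33 | 39.6 | 60.5 | 0 |
| noon | 2.50 | 39.8 | 60.4 | 0 |
| noon | 4.00 | 40.0 | 60.8 | 0 |
| noon | 5.00 | 40.1 | 60.1 | 0 |
| noon | 6.00 | 39.7 | 60.0 | 0 |
| noon | 8.00 | 39.9 | 59.9 | 0.4 |

(standard deviation of a reading: 0.3 percentage points)

- ratio of other capture product to target at 5.0 s
- ratio of other capture product to target at 10 h



Reckon in fractions of the starting material charged. The impurity stands at 0.500. Suppose it takes that much first nucleophile, one for one, and divide what remains by the second nucleophile charged: this usable ratio is 0.200 in the summer run and 0.625 in the noon run. Target over other capture product, divided by the usable ratio, gives 2.59 from the summer reading at 2.00 h and 2.43 from the noon reading at 4.00 h. Their mean, 2.51, is the selectivity factor: target made per other capture product when the usable ratio is one. The two readings differ by 6.46%, so one number is good to about that much.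

Both runs stay flat over the hours read, so for this flask I hold the ratio to 10 h and reckon 1.06. At 5.0 s I assume the impurity has taken little, so the whole charge counts, giving 0.796.

The forecast said 0.95 (0.6 to 1.6) at 5.0 s, above mine, and 1.08 (1 to 1.17) at 10 h, and it widened its early range with the words “If the ratio is set by equilibration, the early kinetic ratio is unconstrained”.

The flask gives 0.798 at 5.0 s and 1.10 at 10 h.

    starting material → intermediate (k = 0.00620 s⁻¹)
    first nucleophile + intermediate → target (k = 4.60 M⁻¹ s⁻¹)
    second nucleophile + intermediate → other capture product (k = 1.80 M⁻¹ s⁻¹)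
    first nucleophile + protic impurity → quenched reagent (k = 0.0840 M⁻¹ s⁻¹)

In this flask, half of the quenching is done by 0.475 min, sooner than half of the making of intermediate at 1.86 min. The early time of 5.0 s comes before that halfway mark, and by 1.00 h the impurity stands at 0%.

In the neighbouring flask with 8.00 equiv of first nucleophile, 2.51 gives 0.212 at 10 h and 0.199 at 5.0 s. The computed values there are 0.215 and 0.199.

(The readings come from a simulation for substances that don't exist; scatter was added.)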